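The plan rests on cutting C8–C9 of the seven-membered ring B (guaiane numbering). The C8 carbinol sits two bonds from methyl-bearing C10. A C8 aldehyde and a C1 isopropenyl group (C9=C10–C14) therefore form an ene pair, and C1 with that group is the stereocentre of (R)-carvone. One Me2AlCl-promoted type 2 carbonyl-ene reaction closes ring B, makes C8–C9, sets C8 and leaves a C10=C14 methylene for late hydrogenation. Its precursor is the ring A cyclopentenone (C3 ketone, C4=C5) bearing the C1 isopropenyl group and, on C5, the chain C6H2–C7H(CHO)–C11Me2(OSiEt3). The C7 centre comes from an auxiliary-controlled dienolate alkylation.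

Key step: step 16

Remark: guaiane numbering is used from the ring contraction onward. β denotes the face of ring B that carries H1, O8, C11 and finally C14. The C3 carbinol centre and the C11 oxirane centre are temporary, so their configuration has no bearing on the target.

Step 1
Reactants: 1 (R)-(−)-carvone
Product: 2 (−)-cis-carveol [(1R,5R)-2-methyl-5-(prop-1-en-2-yl)cyclohex-2-en-1-ol; OH cis to isopropenyl]
Conditions: NaBH4, CeCl3·7H2O, MeOH, −20 to 0 °C
Reagents that add atoms: none
Why: Luche 1,2-reduction, in which axial hydride delivery to the half-chair with equatorial isopropenyl gives the equatorial cis alcohol, a temporary centre (later C3) that steers step 2.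

Step 2
Reactants: 2 (−)-cis-carveol
Product: 3 cis-carveol ring epoxide (oxirane on the former ring alkene; syn to the hydroxyl and to the isopropenyl group)
Conditions: VO(acac)2 (cat.), t-BuOOH, CH2Cl2, 0 °C to rt
Reagents that add atoms: tert-butyl hydroperoxide, CC(C)(C)OO
Why: Hydroxyl-directed vanadium-catalysed epoxidation oxidises only the allylic ring alkene, on the face of the hydroxyl, and leaves the isopropenyl group untouched.

Step 3
Reactants: 3 cis-carveol ring epoxide
Product: 4 pivalate of epoxy alcohol 3
Conditions: PivCl, pyridine, DMAP (cat.), CH2Cl2, 0 °C to rt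
Reagents that add atoms: pivaloyl chloride, CC(C)(C)C(=O)Cl
Why: Standard O-acylation masks the carbinol so that periodate cannot cleave a third C–C bond, and the ester survives acid, amine catalysis and borohydride yet falls off without an extra step in step 10.

Step 4
Reactants: 4 pivalate of epoxy alcohol 3
Product: 6 (3S,5R)-6-oxo-5-(pivaloyloxy)-3-(prop-1-en-2-yl)heptanal, via trans-diol 5 (not isolated)
Conditions: H5IO6, THF–H2O, 0 °C to rt
Reagents that add atoms: water, O
Why: Acid-catalysed epoxide hydrolysis followed in the same flask by Malaprade glycol cleavage opens the ring between the two oxirane carbons, while the isopropenyl alkene and both stereocentres are not involved.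

Step 5
Reactants: 6 (3S,5R)-6-oxo-5-(pivaloyloxy)-3-(prop-1-en-2-yl)heptanal
Product: 8 ring A enal [(3R,5R)-2-methyl-3-(pivaloyloxy)-5-(prop-1-en-2-yl)cyclopent-1-ene-1-carbaldehyde; guaiane C1 R and C3 R], via aldol adduct 7 (not isolated)
Conditions: piperidine (cat.), AcOH (cat.), toluene, 70 °C
Reagents that add atoms: none
Why: Amine-catalysed intramolecular aldol condensation (5-enolexo), in which the aldehyde enamine carbon (future C5) adds to the methyl ketone (future C4) activated by its α-acyloxy group and water is lost to give the tetrasubstituted enal, while C1 is not acidified in the enal and keeps the carvone configuration.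

Step 6
Reactants: 8 ring A enal
Product: 9 ring A allylic alcohol (C6 hydroxymethyl on C5)
Conditions: NaBH4, CeCl3·7H2O, MeOH, 0 °C
Reagents that add atoms: none
Why: Luche 1,2-reduction of the enal spares the pivalate and both alkenes and creates no stereocentre.

Step 7
Reactants: 9 ring A allylic alcohol
Product: 10 ring A allylic bromide (C6 bromomethyl on C5)
Conditions: CBr4, PPh3, CH2Cl2, 0 °C
Reagents that add atoms: carbon tetrabromide, BrC(Br)(Br)Br
Why: Appel bromination under neutral conditions proceeds by SN2 displacement at the primary allylic carbon, so neither allylic transposition nor ester loss is expected.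

Step 8
Reactants: 11 (R)-4-benzyl-2-oxazolidinone; 12 3-methylbut-2-enoyl chloride
Product: 14 (R)-4-benzyl-3-(3-methylbut-2-enoyl)oxazolidin-2-one, via N-lithio oxazolidinone 13 (not isolated)
Conditions: n-BuLi, THF, −78 °C; then 12, −78 to 0 °C
Reagents that add atoms: none
Why: N-acylation of the lithiated auxiliary by the acid chloride is the standard entry to the chiral imide and touches no stereocentre.

Step 9
Reactants: 14 (R)-4-benzyl-3-(3-methylbut-2-enoyl)oxazolidin-2-one; 10 ring A allylic bromide
Product: 16 alkylated imide [(7R)-2-isopropenyl acyl imide; C7 bears C11(=C12H2)CH3 and the C6H2–ring A unit], via sodium dienolate 15 (not isolated)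
Conditions: 14 (1.2 equiv), NaN(SiMe3)2, THF, −78 °C; then 10, −78 to −40 °C
Reagents that add atoms: none
Why: Evans asymmetric alkylation in its deconjugative form, in which γ-deprotonation of the s-cis imide gives the chelated Z(O)-dienolate that is alkylated at its α-carbon C7 on the face away from the benzyl group (7R), and whose slim sp2 substituent carries no β-leaving group, so the β-elimination that threatens a β-silyloxy enolate cannot occur.

Step 10
Reactants: 16 alkylated imide
Product: 17 C3,C8-diol (primary C8 alcohol, allylic C3 alcohol, C7 isopropenyl; 1R,3R,7R)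
Conditions: LiAlH4, THF, 0 °C
Reagents that add atoms: none
Why: Hydride reduction takes the exocyclic imide carbonyl to the C8 primary alcohol without base contact at C7, releases the auxiliary and cleaves the pivalate in the same operation.

Step 11
Reactants: 17 C3,C8-diol
Product: 18 enone alcohol (C3 ketone conjugated with C4=C5; free C8 alcohol; 1R,7R)
Conditions: MnO2, CH2Cl2, rt
Reagents that add atoms: none
Why: Chemoselective MnO2 oxidation converts only the allylic C3 alcohol, and installing the enone now makes the tetrasubstituted C4=C5 alkene electron-poor so that it cannot compete as a bishomoallylic partner in step 12.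

Step 12
Reactants: 18 enone alcohol
Product: 19 C11,C12-epoxide of 18 (mixture at C11)
Conditions: VO(acac)2 (cat.), t-BuOOH, toluene, rt
Reagents that add atoms: tert-butyl hydroperoxide, CC(C)(C)OO
Why: Hydroxyl-directed vanadium-catalysed epoxidation of a homoallylic alcohol reaches only C11=C12 from the C8 oxygen, the remote C1 isopropenyl group and the enone alkene stay inert, and the new C11 centre is erased in step 13.

Step 13
Reactants: 19 C11,C12-epoxide
Product: 20 C3,C8,C11-triol (tertiary C11 carbinol with two methyl groups; mixture at C3)
Conditions: LiAlH4, Et2O, 0 °C to rt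
Reagents that add atoms: none
Why: SN2 hydride opening of the 2,2-disubstituted oxirane at its CH2 carbon C12 gives the C11 tertiary alcohol, and the parallel 1,2-reduction of the β,β-disubstituted enone is accepted because step 14 reverses it at no extra cost.

Step 14
Reactants: 20 C3,C8,C11-triol
Product: 21 hydroxy keto aldehyde (C3 enone, C8 aldehyde, free C11 alcohol; 1R,7R)
Conditions: Dess–Martin periodinane (2.5 equiv), NaHCO3, CH2Cl2, 0 °C to rt
Reagents that add atoms: none
Why: Buffered Dess–Martin oxidation converts the primary C8 and the allylic C3 alcohol in one pass, cannot oxidise the tertiary C11 alcohol, and is non-basic enough to leave C7 and C1 unenolised.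

Step 15
Reactants: 21 hydroxy keto aldehyde
Product: 22 ene precursor [ring A enone with C1 isopropenyl and the C5 side chain C6H2–C7H(CHO)–C11Me2(OSiEt3); 1R,7R]
Conditions: Et3SiOTf, 2,6-lutidine, CH2Cl2, −78 to −20 °C
Reagents that add atoms: triethylsilyl trifluoromethanesulfonate, CC[Si](CC)(CC)OS(=O)(=O)C(F)(F)F
Why: Silyl triflate silylation of a hindered tertiary alcohol works at low temperature with a hindered pyridine base that is too weak to enolise the aldehyde or the enone.

Step 16
Reactants: 22 ene precursor
Product: 24 (1R,7S,8R)-8-hydroxy-11-(triethylsilyloxy)guaia-4,10(14)-dien-3-one, via aluminium alkoxide 23 (not isolated)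
Conditions: Me2AlCl (3 equiv), CH2Cl2 (0.01 M), −78 to −30 °C; aq. potassium sodium tartrate
Reagents that add atoms: none
Why: Me2AlCl (used in excess because the first equivalent is held by the more basic C3 enone oxygen) activates the C8 aldehyde, the unsubstituted alkene terminus C9 attacks C8 while charge builds at tertiary C10, a C14 hydrogen passes to oxygen through a six-membered array, and the resulting alcohol complex loses methane to give alkoxide 23, so no protic acid remains that could move the new alkene. The closest known reaction type is the Lewis-acid-promoted type 2 intramolecular carbonyl-ene cyclisation of 1-methylvinyl aldehydes of the 6-methylhept-6-enal kind to 3-methylenecycloheptanols. Ring B closes as a seven-membered ring in the type 2 mode: the tether C1–C5–C6–C7 hangs on the central ene carbon C10, C8–C9 is the only new skeletal bond and C10=C14 ends up exocyclic. C8 is the only new stereocentre and is controlled by three cooperating elements: the hydrogen transfer forces O8 and C14 into a 1,3-diaxial-like, bicyclo[4.3.1]-type array, the flat ring A fusion admits only the chair-like ring B with H1 axial and C2 equatorial, and in that chair the bulky C7 substituent is equatorial, so the axial O8 comes out cis to it (8R). The step needs chemoselectivity for the isopropenyl group over C4=C5, which the electron-poor enone secures, and hydrogen transfer from C14 instead of C1, which geometry secures because H1 cannot reach the oxygen, so C1 keeps its configuration. The tertiary triethylsilyl ether prevents aluminium alkoxide formation and retro-aldol cleavage at C11 and provides the equatorial anchor.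

Step 17
Reactants: 24 ene product
Product: 25 C8 isobutyrate of 24
Conditions: isobutyryl chloride, pyridine, DMAP (cat.), CH2Cl2, 0 °C to rt
Reagents that add atoms: isobutyryl chloride, CC(C)C(=O)Cl
Why: DMAP-catalysed acylation installs the final C8 ester with retention, removes the hydroxyl that could steer a metal to the β face, and enlarges the β-face shield for step 18.

Step 18
Reactants: 25 C8 isobutyrate
Product: 26 (1R,7S,8R,10S)-8-isobutyryloxy-11-(triethylsilyloxy)guai-4-en-3-one
Conditions: H2 (1 atm), RhCl(PPh3)3 (cat.), benzene, rt
Reagents that add atoms: none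
Why: Homogeneous hydrogenation selects the unhindered 1,1-disubstituted alkene over the tetrasubstituted enone and should add hydrogen syn from the α face of C10, opposite the axial C8 ester and the C7 group, which places C14 on the β face (10S, methyl cis to H1 and O8).

Step 19
Reactants: 26 dihydro silyl ether
Product: 27 (1R,7S,8R,10S)-11-hydroxy-8-isobutyryloxyguai-4-en-3-one
Conditions: HF·pyridine, pyridine, THF, 0 °C to rt
Reagents that add atoms: none
Why: Fluoride-mediated desilylation under mildly acidic conditions frees the tertiary alcohol without forming an alkoxide, so ester migration from O8 to O11 and enolisation at C1 are avoided.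

Step 20
Reactants: 27 C11 alcohol
Product: 28 target (CNP0197994.1) [(1R,7S,8R,10S)-11-acetoxy-8-isobutyryloxyguai-4-en-3-one]
Conditions: Ac2O, DMAP, Et3N, CH2Cl2, rt to 40 °C
Reagents that add atoms: acetic anhydride, CC(=O)OC(C)=O
Why: DMAP-promoted (Steglich-type) acetylation is the established way to esterify hindered tertiary alcohols and touches no stereocentre.

Compound list
1 | (R)-(−)-carvone | CC1=CC[C@H](CC1=O)C(C)=C | starting material
2 | (−)-cis-carveol (1R,5R) | CC1=CC[C@H](C[C@H]1O)C(C)=C | intermediate
3 | cis-carveol ring epoxide, oxirane syn to OH | C[C@]12O[C@H]1C[C@H](C[C@H]2O)C(C)=C | intermediate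
4 | pivalate of 3 | C[C@]12O[C@H]1C[C@H](C[C@H]2OC(=O)C(C)(C)C)C(C)=C | intermediate
5 | trans-diol from hydrolysis of 4 (not isolated) | CC1(O)C(O)C[C@H](C[C@H]1OC(=O)C(C)(C)C)C(C)=C | intermediate
6 | (3S,5R)-6-oxo-5-(pivaloyloxy)-3-(prop-1-en-2-yl)heptanal | CC(=O)[C@H](OC(=O)C(C)(C)C)C[C@@H](CC=O)C(C)=C | intermediate
7 | cyclised aldol adduct (not isolated) | CC1(O)C(C=O)[C@H](C[C@H]1OC(=O)C(C)(C)C)C(C)=C | intermediate
8 | ring A enal | CC1=C(C=O)[C@H](C[C@H]1OC(=O)C(C)(C)C)C(C)=C | intermediate
9 | ring A allylic alcohol | CC1=C(CO)[C@H](C[C@H]1OC(=O)C(C)(C)C)C(C)=C | intermediate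
10 | ring A allylic bromide | CC1=C(CBr)[C@H](C[C@H]1OC(=O)C(C)(C)C)C(C)=C | intermediate
11 | (R)-4-benzyl-2-oxazolidinone | O=C1N[C@H](Cc2ccccc2)CO1 | starting material
12 | 3-methylbut-2-enoyl chloride | CC(C)=CC(=O)Cl | starting material
13 | N-lithio-(R)-4-benzyl-2-oxazolidinone (not isolated) | [Li+].O=C1[N-][C@H](Cc2ccccc2)CO1 | intermediate
14 | (R)-4-benzyl-3-(3-methylbut-2-enoyl)oxazolidin-2-one | CC(C)=CC(=O)N1[C@H](Cc2ccccc2)COC1=O | intermediate
15 | sodium Z(O)-dienolate of 14 (not isolated) | [Na+].[O-]/C(=C\C(C)=C)N1[C@H](Cc2ccccc2)COC1=O | intermediate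
16 | alkylated imide (1R,3R,7R) | C=C(C)[C@@H](CC1=C(C)[C@H](OC(=O)C(C)(C)C)C[C@@H]1C(C)=C)C(=O)N1[C@H](Cc2ccccc2)COC1=O | intermediate
17 | C3,C8-diol | C=C(C)[C@@H](CC1=C(C)[C@H](O)C[C@@H]1C(C)=C)CO | intermediate
18 | enone alcohol | C=C(C)[C@@H](CC1=C(C)C(=O)C[C@@H]1C(C)=C)CO | intermediate
19 | C11,C12-epoxide (mixture at C11) | CC1(CO1)[C@@H](CC2=C(C)C(=O)C[C@@H]2C(C)=C)CO | intermediate
20 | C3,C8,C11-triol (mixture at C3) | CC(C)(O)[C@@H](CC1=C(C)C(O)C[C@@H]1C(C)=C)CO | intermediate
21 | hydroxy keto aldehyde | CC(C)(O)[C@@H](CC1=C(C)C(=O)C[C@@H]1C(C)=C)C=O | intermediate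
22 | ene precursor | C=C(C)[C@H]1CC(=O)C(C)=C1C[C@@H](C=O)C(C)(C)O[Si](CC)(CC)CC | intermediate
23 | chloro(methyl)aluminium alkoxide of 24 (not isolated) | C=C1C[C@@H](O[Al](C)Cl)[C@@H](C(C)(C)O[Si](CC)(CC)CC)CC2=C(C)C(=O)C[C@H]12 | intermediate
24 | 10(14)-methylene hydroazulenone with free C8 hydroxyl | C=C1C[C@@H](O)[C@@H](C(C)(C)O[Si](CC)(CC)CC)CC2=C(C)C(=O)C[C@H]12 | intermediate
25 | C8 isobutyrate | C=C1C[C@@H](OC(=O)C(C)C)[C@@H](C(C)(C)O[Si](CC)(CC)CC)CC2=C(C)C(=O)C[C@H]12 | intermediate
26 | 10S dihydro silyl ether | C[C@H]1C[C@@H](OC(=O)C(C)C)[C@@H](C(C)(C)O[Si](CC)(CC)CC)CC2=C(C)C(=O)C[C@H]12 | intermediate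
27 | C11 tertiary alcohol | C[C@H]1C[C@@H](OC(=O)C(C)C)[C@@H](C(C)(C)O)CC2=C(C)C(=O)C[C@H]12 | intermediate
28 | CNP0197994.1 | CC(=O)OC(C)(C)[C@H]1CC2=C(C)C(=O)C[C@@H]2[C@@H](C)C[C@H]1OC(=O)C(C)C | target

Total step count: 20. Longest linear sequence: 19 (steps 1–7 and 9–20, from carvone).

Steps most likely to fail

Step 16. The closure may leave the concerted path. The C10 cation could lose a proton from C1 or C9 to give ring or conjugated alkenes, chloride could be captured at C10, or the Lewis acid could strip the silyl ether and trigger β-elimination. The fallback forms the same C8–C9 bond with reversed polarity and sets out from 22. Ene-type allylic chlorination of the isopropenyl group (NCS, PhSeCl cat., CH2Cl2) should give the 2-(chloromethyl)vinyl aldehyde F1. Treatment with CrCl2 and LiI in THF at high dilution (intramolecular Nozaki–Hiyama–Kishi-type allylation, tolerant of the enone) should then deliver the homoallylic alcohol with the exocyclic methylene. The route is rejoined at 24.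

Step 18. Facial selectivity at C10 may be poor, or a rhodium hydride may move the exocyclic alkene into the ring before reduction. The fallback changes the substrate that controls the face and sets out from 24. Silylation with t-BuMe2SiOTf and 2,6-lutidine gives the 8-O-tert-butyldimethylsilyl ether F2, whose larger axial group shields the β face more strongly. Hydrogenation over RhCl(PPh3)3 then gives the 10S bis-silyl ether F3. Aqueous HF in MeCN removes both silyl groups to give the 8,11-diol F4. Isobutyryl chloride with pyridine acylates only the secondary C8 hydroxyl, and the route is rejoined at 27.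

Step 14. The unprotected β-hydroxy aldehyde may suffer retro-aldol loss of acetone, dehydration to the conjugated enal or epimerisation at C7 before it is silylated. The fallback protects first and sets out from 20. Excess Et3SiOTf with 2,6-lutidine gives the tris(triethylsilyl) ether F5. Brief solvolysis with pyridinium p-toluenesulfonate in MeOH–CH2Cl2 at 0 °C removes the primary and the allylic secondary silyl groups but not the tertiary one, giving the C11-silylated diol F6. Dess–Martin oxidation of both free alcohols then rejoins the route at 22.

Further compounds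
F1 | step 16 | 2-(chloromethyl)vinyl analogue of 22 (C9 chloride, C10=C14) | C=C(CCl)[C@H]1CC(=O)C(C)=C1C[C@@H](C=O)C(C)(C)O[Si](CC)(CC)CC
F2 | step 18 | 8-O-tert-butyldimethylsilyl ether of 24 | C=C1C[C@@H](O[Si](C)(C)C(C)(C)C)[C@@H](C(C)(C)O[Si](CC)(CC)CC)CC2=C(C)C(=O)C[C@H]12
F3 | step 18 | 10S dihydro bis-silyl ether | C[C@H]1C[C@@H](O[Si](C)(C)C(C)(C)C)[C@@H](C(C)(C)O[Si](CC)(CC)CC)CC2=C(C)C(=O)C[C@H]12
F4 | step 18 | (1R,7S,8R,10S)-8,11-dihydroxyguai-4-en-3-one | C[C@H]1C[C@@H](O)[C@@H](C(C)(C)O)CC2=C(C)C(=O)C[C@H]12
F5 | step 14 | tris(triethylsilyl) ether of 20 | CC[Si](CC)(CC)OC(C)(C)[C@@H](CC1=C(C)C(O[Si](CC)(CC)CC)C[C@@H]1C(C)=C)CO[Si](CC)(CC)CC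
F6 | step 14 | C11-triethylsilyl ether of 20 with free C3 and C8 hydroxyls | CC[Si](CC)(CC)OC(C)(C)[C@@H](CC1=C(C)C(O)C[C@@H]1C(C)=C)CO
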